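No rate constant stands on the board, so we start with what needs none: where a curve stops.

| setting | eta | zeta | Sunday's | Saturday's | Wednesday's |
|---|---|---|---|---|---|
| starting material | 31 mM (in portions, 2) | 270 mM (in portions, 2) | 40 mM (in portions, 2) | 120 mM (in portions, 2) | 400 mM (in portions, 2) |
| partner | 60 mM | 60 mM | 60.0 mM | 60.0 mM | 60.0 mM |
| protic impurity | 4 mM | 4 mM | 4.00 mM | 4.00 mM | 4.00 mM |
| solid reagent | 60 mM | 60 mM | 60.0 mM | 60.0 mM | 60.0 mM |
| remark | run made earlier; portions every 8.0 min | run made earlier; portions every 8.0 min | the portions of starting material follow each other after 8.0 min, the first at the start | the portions of starting material follow each other after 8.0 min, the first at the start | the portions of starting material follow each other after 8.0 min, the first at the start |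
| time |  |  | 5.0 h | 5.0 h | 5.0 h |

| run | time / h | product / % | starting material / % |
|---|---|---|---|
| eta | 0.417 | 2 | 92 |
| eta | 1.00 | 2 | 80 |
| eta | 2.00 | 2 | 67 |
| eta | 5.00 | 14 | 34 |
| zeta | 0.667 | 0 | 96 |
| zeta | 2.00 | 0 | 86 |
| zeta | 3.00 | 0 | 80 |
| zeta | 5.00 | 3 | 80 |

(standard deviation of a reading: 2 percentage points)
- the numbers in the tables scatter by 2 percentage points (one standard deviation)
- at the start none of the solid reagent is in solution
- "hardly changes" means that all values lie within two and a half points (for a concentration: within two and a half percent of the largest)
* [product] at the end for Sunday's, Saturday's, Wednesday's, in this order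
* the course of these numbers from the first flask to the last (hardly changes / falls, then rises / falls all the way / rises, then falls / rises all the way)

Which charge is small in the zeta run? The solid reagent, at 60 mM against 270 mM of starting material, so it is the candidate for limiting reagent.

What does its balance predict? If each unit of solid reagent takes at most one of starting material, the loss must stop near the charge, the way a tank stops draining when it is empty, whatever its time constant.

Does it stop? Starting material reads 86% at 2.00 h, 80% at 3.00 h and 80% at 5.00 h. So I name the loss at that level the consumption cap: 54.0 mM for this charge of solid reagent.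

But that is not 60 mM. True, the gap is 6.00 mM, and a reading on this flask scatters by 5.40 mM, so I leave the gap unexplained.

Does the eta run feel the cap? No: its last reading shows a loss of 20.5 mM, below the cap, and it was still falling.

And the new flasks? Sunday's charge of 40 mM lies below the cap, so eta's percentage should carry over, and my figure for product there is 5.60 mM. Wednesday's charge of 400 mM lies far above it, so I expect about 86.5% of its starting material to remain, which is an estimate and no bound, since the cap is read off readings that scatter by 5.40 mM. Its loss should then be near zeta's, so I carry zeta's product in concentration, not percent: 8.10 mM, give or take 5.40 mM. For Saturday's flask no reading stands near its charge, so I give no product figure.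

The forecast gives 5.5 mM, 10.5 mM and 7 mM, a course that rises, then falls, and holds “so the reagent is consumed stoichiometrically”; its Wednesday's figure lies below mine.

The flasks end at 6.13 mM, 8.51 mM and 5.18 mM of product, so the row rises, then falls, turning at 110 mM of starting material.

    starting material + reagent → open intermediate (k = 0.00406 M⁻¹ s⁻¹)
    reagent + partner → second intermediate (k = 0.00455 M⁻¹ s⁻¹)
    open intermediate + second intermediate → product (k = 0.00175 M⁻¹ s⁻¹)
    starting material + protic impurity → quenched substrate (k = 0.0195 M⁻¹ s⁻¹)
    solid reagent ⇌ reagent, rate k5*(cs5 - [reagent]) while solid is left; crystals form when [reagent] > cs5 (solubility = 36.0 mM, k = 1.85 × 10⁻⁴ s⁻¹)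

My Sunday's figure is 0.530 mM low, and my Wednesday's is 2.92 mM high, inside its scatter. Now the cap again. Saturday's flask ends with 64.9% of its starting material, a loss of 42.1 mM, below the cap of 54.0 mM. Wednesday's flask ends with 86.2% against my estimate of 86.5%, a loss of 55.2 mM, above the cap by 1.29 mM, which is less than the scatter of 5.40 mM.

The readings were generated by integration on assumed constants, and the scatter is random.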